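Ring D of the target (N5, C4a, C13a, C13, C12b) is an indole pyrrole: C13 carries a carbonyl carbon, C12b an indol-2-yl group, and Br at C3 lies para to C13a. It is therefore disconnected at C13–C13a and N5–C12b. In one operation, oxygen conjugate addition of an N-arylhydroxylamine to an ynoate, a [3,3] shift that breaks the N–O bond, and cyclodehydration assemble the 2,2'-biindole-3-carboxylate. The precursors are N-(3-bromophenyl)hydroxylamine and methyl 3-(1-Boc-indol-2-yl)propiolate. A two-carbon acetal then links N5 to C7a (ring C), and the ester is adjusted to the aldehyde.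

Key step: step 4

Remark on the chemistry: positions carry the 12H-pyrido[1,2-a:3,4-b']diindole numbering (ring D: N5, C4a, C13a, C13, C12b; ring C: N5, C6, C7, C7a, C12a, C12b). The double-bond geometry of 8 is left open because either isomer can reach the rearrangement transition state. Hydroxylamine 2 is assumed to be used freshly prepared.

Step 1
Reactants: 1 1-bromo-3-nitrobenzene
Product: 2 N-(3-bromophenyl)hydroxylamine
Conditions: Zn dust, NH4Cl, EtOH–H2O, 0 °C → rt
Reagents that add atoms: none
Why: Zinc in NH4Cl-buffered aqueous ethanol is the classical partial reduction of a nitroarene, which should stop at the N-arylhydroxylamine when kept cold and leave the aryl bromide untouched.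

Step 2
Reactants: 3 tert-butyl indole-1-carboxylate
Product: 5 tert-butyl 2-iodoindole-1-carboxylate, via tert-butyl 2-lithioindole-1-carboxylate 4 (not isolated)
Conditions: LiN(i-Pr)2, THF, −78 °C; then I2, −78 °C → rt
Reagents that add atoms: iodine, II
Why: Carbamate-directed lithiation (directed metalation) of the indole C2–H by the hindered amide base at −78 °C, where the Boc group resists attack and migration, followed by iodinolysis of the C–Li bond, should give the 2-iodide.

Step 3
Reactants: 5 tert-butyl 2-iodoindole-1-carboxylate; 6 methyl propiolate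
Product: 7 methyl 3-[1-(tert-butoxycarbonyl)indol-2-yl]propiolate
Conditions: Pd(PPh3)2Cl2 (cat.), CuI (cat.), K2CO3, THF, 65 °C, excess 6 added in portions
Reagents that add atoms: none
Why: Sonogashira coupling at the C2–I bond, which adds readily to zerovalent palladium, run with K2CO3 in place of an amine base so that the propiolate is not consumed by amine conjugate addition and oligomerisation.

Step 4
Reactants: 2 N-(3-bromophenyl)hydroxylamine; 7 methyl 3-[1-(tert-butoxycarbonyl)indol-2-yl]propiolate
Product: 10 methyl 6-bromo-2-[1-(tert-butoxycarbonyl)indol-2-yl]-1H-indole-3-carboxylate, via O-alkenyl hydroxylamine 8 (not isolated), via ortho-aminoaryl keto ester 9 (not isolated)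
Conditions: DABCO (cat.), THF, 0 °C → rt; chromatographic removal of the 4-bromo regioisomer
Reagents that add atoms: none
Why: DABCO, as nucleophilic or general-base catalyst, should deliver the hydroxylamine oxygen of 2 in an oxa-Michael addition to the β-carbon of ynoate 7 (the carbon bearing the indolyl group), giving the N-aryl-O-alkenyl hydroxylamine 8. The weak N–O bond of 8 then breaks in a hetero-Cope [3,3] sigmatropic shift that joins the ester-bearing carbon (C13) to an ortho carbon of the bromoarene (C13a), and tautomerisation restores the benzene ring to give the β-keto ester 9. The aniline nitrogen of 9 attacks the ketone carbon (C12b) in a 5-exo-trig closure, and loss of water aromatises ring D. The closest known reaction type is the amine-catalysed annulation of N-arylhydroxylamines with electron-poor alkynes to indole-3-carboxylates, shown mainly for terminal and symmetrical alkynes; no stereocentre is formed. Two selectivities are needed: O- rather than N-addition at the indolyl-bearing alkyne carbon, which the base catalyst and the ynoate polarisation (kept undamped by the electron-withdrawing Boc group on the indole nitrogen) should secure, and rearrangement to the ortho carbon para to Br rather than the one flanked by Br, which is favoured only on steric grounds, so the minor isomer has to be separated. The mild temperature should leave both the aryl bromide and the Boc group intact.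

Step 5
Reactants: 10 methyl 6-bromo-2-[1-(tert-butoxycarbonyl)indol-2-yl]-1H-indole-3-carboxylate; 11 bromoacetaldehyde diethyl acetal
Product: 12 methyl 6-bromo-1-(2,2-diethoxyethyl)-2-[1-(tert-butoxycarbonyl)indol-2-yl]indole-3-carboxylate
Conditions: Cs2CO3, DMF, 80 °C
Reagents that add atoms: none
Why: The N5–H of the indole-3-carboxylate is a vinylogous carbamate N–H, acidic enough for Cs2CO3, and its anion should undergo SN2 N-alkylation while the Boc group masks the other indole nitrogen.

Step 6
Reactants: 12 methyl 6-bromo-1-(2,2-diethoxyethyl)-2-[1-(tert-butoxycarbonyl)indol-2-yl]indole-3-carboxylate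
Product: 15 methyl 3-bromo-12H-pyrido[1,2-a:3,4-b']diindole-13-carboxylate, via Boc-free diethyl acetal 13 (not isolated), via 7-ethoxy-6,7-dihydro adduct 14 (not isolated)
Conditions: CF3CO2H, CH2Cl2, 0 °C → rt
Reagents that add atoms: none
Why: Trifluoroacetic acid should cleave the indole N-Boc carbamate (13) and ionise the acetal to an oxocarbenium ion, which the nucleophilic indole C3 (C7a) captures in a six-membered intramolecular Friedel–Crafts (Pomeranz–Fritsch-type) cyclisation to 14, from which loss of ethanol aromatises ring C.

Step 7
Reactants: 15 methyl 3-bromo-12H-pyrido[1,2-a:3,4-b']diindole-13-carboxylate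
Product: 16 (3-bromo-12H-pyrido[1,2-a:3,4-b']diindol-13-yl)methanol
Conditions: i-Bu2AlH (excess), THF, −78 → 0 °C; aq. potassium sodium tartrate
Reagents that add atoms: none
Why: Excess i-Bu2AlH (one equivalent is spent on N12–H) should reduce the vinylogous-carbamate ester to the primary alcohol (hydride reduction of an ester), with low temperature and a non-acidic tartrate work-up protecting the ionisable heteroaryl carbinol, which is carried on crude.

Step 8
Reactants: 16 (3-bromo-12H-pyrido[1,2-a:3,4-b']diindol-13-yl)methanol
Product: 17 3-bromo-12H-pyrido[1,2-a:3,4-b']diindole-13-carbaldehyde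
Conditions: activated MnO2, CH2Cl2–THF, rt
Reagents that add atoms: none
Why: MnO2 oxidation of a benzylic-type alcohol should stop cleanly at the aldehyde, which is stabilised as a vinylogous formamide hydrogen-bonded to N12–H.

Compound list
1 | 1-bromo-3-nitrobenzene | O=[N+]([O-])c1cccc(Br)c1 | starting material
2 | N-(3-bromophenyl)hydroxylamine | ONc1cccc(Br)c1 | intermediate
3 | tert-butyl indole-1-carboxylate | CC(C)(C)OC(=O)n1ccc2ccccc12 | starting material
4 | tert-butyl 2-lithioindole-1-carboxylate; not isolated | [Li]c1cc2ccccc2n1C(=O)OC(C)(C)C | intermediate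
5 | tert-butyl 2-iodoindole-1-carboxylate | CC(C)(C)OC(=O)n1c(I)cc2ccccc12 | intermediate
6 | methyl propiolate | C#CC(=O)OC | starting material
7 | methyl 3-[1-(tert-butoxycarbonyl)indol-2-yl]propiolate | COC(=O)C#Cc1cc2ccccc2n1C(=O)OC(C)(C)C | intermediate
8 | methyl 3-{[(3-bromophenyl)amino]oxy}-3-[1-(tert-butoxycarbonyl)indol-2-yl]prop-2-enoate; alkene geometry not defined; not isolated | COC(=O)C=C(ONc1cccc(Br)c1)c1cc2ccccc2n1C(=O)OC(C)(C)C | intermediate
9 | methyl 2-(2-amino-4-bromophenyl)-3-[1-(tert-butoxycarbonyl)indol-2-yl]-3-oxopropanoate; racemic and enolisable; not isolated | COC(=O)C(c1ccc(Br)cc1N)C(=O)c1cc2ccccc2n1C(=O)OC(C)(C)C | intermediate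
10 | methyl 6-bromo-2-[1-(tert-butoxycarbonyl)indol-2-yl]-1H-indole-3-carboxylate | COC(=O)c1c(-c2cc3ccccc3n2C(=O)OC(C)(C)C)[nH]c2cc(Br)ccc12 | intermediate
11 | bromoacetaldehyde diethyl acetal | CCOC(CBr)OCC | starting material
12 | methyl 6-bromo-1-(2,2-diethoxyethyl)-2-[1-(tert-butoxycarbonyl)indol-2-yl]indole-3-carboxylate | CCOC(Cn1c(-c2cc3ccccc3n2C(=O)OC(C)(C)C)c(C(=O)OC)c2ccc(Br)cc12)OCC | intermediate
13 | methyl 6-bromo-1-(2,2-diethoxyethyl)-2-(1H-indol-2-yl)indole-3-carboxylate; not isolated | CCOC(Cn1c(-c2cc3ccccc3[nH]2)c(C(=O)OC)c2ccc(Br)cc12)OCC | intermediate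
14 | methyl 3-bromo-7-ethoxy-6,7-dihydro-12H-pyrido[1,2-a:3,4-b']diindole-13-carboxylate; racemic at C7; not isolated | CCOC1Cn2c3cc(Br)ccc3c(C(=O)OC)c2-c2[nH]c3ccccc3c21 | intermediate
15 | methyl 3-bromo-12H-pyrido[1,2-a:3,4-b']diindole-13-carboxylate | COC(=O)c1c2ccc(Br)cc2n2ccc3c4ccccc4[nH]c3c12 | intermediate
16 | (3-bromo-12H-pyrido[1,2-a:3,4-b']diindol-13-yl)methanol | OCc1c2ccc(Br)cc2n2ccc3c4ccccc4[nH]c3c12 | intermediate
17 | 3-bromo-12H-pyrido[1,2-a:3,4-b']diindole-13-carbaldehyde | O=Cc1c2ccc(Br)cc2n2ccc3c4ccccc4[nH]c3c12 | target

Total step count: 8.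
Longest linear sequence: 7 steps (steps 2 to 8, from tert-butyl indole-1-carboxylate); step 1 is a one-step side branch that joins at step 4.

Steps most likely to fail

Step 4. What may go wrong: addition of the hydroxylamine through nitrogen instead of oxygen to the hindered internal ynoate, or unselective rearrangement to both ortho carbons. Fallback: setting out from 7, commercial 3-bromoaniline is added across the ynoate in a conjugate hydroamination (AgOTf cat., MeOH, 60 °C) to give methyl (Z)-3-(3-bromoanilino)-3-[1-(tert-butoxycarbonyl)indol-2-yl]acrylate F1. Oxidative C–H cyclisation of this N-aryl enamino ester (Pd(OAc)2 cat., Cu(OAc)2, K2CO3, DMF, 80 °C) then forms the same C13–C13a bond, preferentially at the less hindered ortho carbon. The copper oxidant should return palladium to the divalent state before zerovalent palladium can insert into C–Br. The fallback rejoins the route at 10.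

Step 5. What may go wrong: slow SN2 displacement by the hindered, ester-stabilised N5 anion on a β-branched bromide, so that Boc transfer or loss competes at the temperature required. Fallback: setting out from 10, N-allylation with the far more reactive allyl bromide (K2CO3, DMF, rt) gives methyl 1-allyl-6-bromo-2-[1-(tert-butoxycarbonyl)indol-2-yl]indole-3-carboxylate F2. Lemieux–Johnson cleavage (OsO4 cat., NaIO4, 2,6-lutidine, dioxane–H2O) gives methyl 6-bromo-2-[1-(tert-butoxycarbonyl)indol-2-yl]-1-(2-oxoethyl)indole-3-carboxylate F3. Trifluoroacetic acid in CH2Cl2 then removes Boc and cyclodehydrates the aldehyde onto C7a, rejoining the route at 15.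

Step 7. What may go wrong: ionisation of the electron-rich carbinol during reduction or work-up (over-reduction to a 13-methyl group, oligomerisation), or incomplete reduction of the deactivated ester. Fallback: setting out from 15, saponification (KOH, aq. EtOH, reflux) gives 3-bromo-12H-pyrido[1,2-a:3,4-b']diindole-13-carboxylic acid F4. Warming in acetic acid protodecarboxylates this indole-3-carboxylic acid to 3-bromo-12H-pyrido[1,2-a:3,4-b']diindole F5. Vilsmeier–Haack formylation (POCl3, DMF, 0 °C → rt; aq. NaOAc) at C13, the most nucleophilic position of the ring system, then gives the target, rejoining the route at 17.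

Further compounds
F1 | step 4 | methyl (Z)-3-(3-bromoanilino)-3-[1-(tert-butoxycarbonyl)indol-2-yl]acrylate | COC(=O)/C=C(\Nc1cccc(Br)c1)c1cc2ccccc2n1C(=O)OC(C)(C)C
F2 | step 5 | methyl 1-allyl-6-bromo-2-[1-(tert-butoxycarbonyl)indol-2-yl]indole-3-carboxylate | C=CCn1c(-c2cc3ccccc3n2C(=O)OC(C)(C)C)c(C(=O)OC)c2ccc(Br)cc12
F3 | step 5 | methyl 6-bromo-2-[1-(tert-butoxycarbonyl)indol-2-yl]-1-(2-oxoethyl)indole-3-carboxylate | O=CCn1c(-c2cc3ccccc3n2C(=O)OC(C)(C)C)c(C(=O)OC)c2ccc(Br)cc12
F4 | step 7 | 3-bromo-12H-pyrido[1,2-a:3,4-b']diindole-13-carboxylic acid | OC(=O)c1c2ccc(Br)cc2n2ccc3c4ccccc4[nH]c3c12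
F5 | step 7 | 3-bromo-12H-pyrido[1,2-a:3,4-b']diindole | c1c2ccc(Br)cc2n2ccc3c4ccccc4[nH]c3c12
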